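**Retrosynthetic overview**
- Target ⇐ 6'-hydroxy-5,6,7,2',3',4'-hexamethoxyflavone by chelation-directed cleavage of the peri 5-OMe; that phenol ⇐ its 6'-O-benzyl ether by hydrogenolysis.
- Benzyl-protected flavone ⇐ 2'-hydroxychalcone by I2/DMSO oxidative cyclisation; the pyranone ring C is the only ring built, and it is built last.
- Chalcone ⇐ Claisen–Schmidt aldol condensation (key C–C bond, future C2–C3) of 2'-hydroxy-4',5',6'-trimethoxyacetophenone with 2-benzyloxy-4,5,6-trimethoxybenzaldehyde.
- Both aryl partners ⇐ 3,4,5-trimethoxyphenol (C-acetylation on one side; O-benzylation then Vilsmeier formylation on the other); rings A and B are bought intact.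

Assumption: the target has no stereocentre and no configurationally stable axis, so it is achiral and needs no enantiocontrol; equivalents are indicative.

**Step 1**
Reactants: 1 3,4,5-trimethoxyphenol
Product: 3 1-(2-hydroxy-4,5,6-trimethoxyphenyl)ethanone (2'-hydroxy-4',5',6'-trimethoxyacetophenone), via difluoroboron chelate 2 (not isolated)
Conditions: AcOH, BF3·OEt2 (3 equiv), 90 °C, 3 h; then H2O, 60 °C
Reagents that add atoms: acetic acid CC(O)=O
Why: BF3-mediated Friedel–Crafts (Fries-type) C-acylation occurs ortho to the OH at one of the two equivalent free positions of this very electron-rich phenol, the product being held as its BF2 chelate until aqueous hydrolysis; no stereocentre is formed.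

**Step 2**
Reactants: 1 3,4,5-trimethoxyphenol
Product: 4 5-(benzyloxy)-1,2,3-trimethoxybenzene
Conditions: BnBr (1.1 equiv), K2CO3, DMF, 60 °C
Reagents that add atoms: benzyl bromide BrCc1ccccc1
Why: Williamson ether synthesis of a phenoxide with a reactive benzylic halide is essentially quantitative and masks the phenol for the later base-mediated aldol step.

**Step 3**
Reactants: 4 5-(benzyloxy)-1,2,3-trimethoxybenzene
Product: 6 2-(benzyloxy)-4,5,6-trimethoxybenzaldehyde, via aryl iminium chloride 5 (not isolated)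
Conditions: POCl3 (1.5 equiv), DMF, 0 → 70 °C, 3 h; then ice–H2O, rt
Reagents that add atoms: N,N-dimethylformamide CN(C)C=O; water O
Why: Vilsmeier–Haack formylation attacks one of the two symmetry-equivalent free positions, each activated ortho/para by three alkoxy groups, so only one aldehyde can form after hydrolysis of the iminium salt.

**Step 4**
Reactants: 3 1-(2-hydroxy-4,5,6-trimethoxyphenyl)ethanone; 6 2-(benzyloxy)-4,5,6-trimethoxybenzaldehyde
Product: 8 (E)-3-[2-(benzyloxy)-4,5,6-trimethoxyphenyl]-1-(2-hydroxy-4,5,6-trimethoxyphenyl)prop-2-en-1-one, via aldol adduct 7 (not isolated)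
Conditions: KOH (50% aq, 10 equiv), EtOH, rt, 48–72 h; then 2 M HCl to pH 3
Reagents that add atoms: none
Why: In this Claisen–Schmidt (crossed aldol) condensation only the methyl ketone can enolise and the aldehyde cannot self-condense, and E1cB dehydration of the racemic β-hydroxy ketone gives the conjugated E-chalcone as the thermodynamic product, leaving no stereocentre.

**Step 5**
Reactants: 8 (E)-3-[2-(benzyloxy)-4,5,6-trimethoxyphenyl]-1-(2-hydroxy-4,5,6-trimethoxyphenyl)prop-2-en-1-one
Product: 10 2-[2-(benzyloxy)-4,5,6-trimethoxyphenyl]-5,6,7-trimethoxy-4H-chromen-4-one (6'-benzyloxy-5,6,7,2',3',4'-hexamethoxyflavone), via flavanone 9 (not isolated)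
Conditions: I2 (10 mol %), DMSO, 130 °C, 3 h
Reagents that add atoms: none
Why: In this I2/DMSO oxidative cyclisation the only free phenol closes by intramolecular oxa-Michael addition to the racemic flavanone, which iodine dehydrogenates to the flavone while DMSO re-oxidises HI to I2, so the transient C2 stereocentre is erased.

**Step 6**
Reactants: 10 6'-benzyloxy-5,6,7,2',3',4'-hexamethoxyflavone
Product: 11 2-(2-hydroxy-4,5,6-trimethoxyphenyl)-5,6,7-trimethoxy-4H-chromen-4-one (6'-hydroxy-5,6,7,2',3',4'-hexamethoxyflavone)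
Conditions: H2 (1 atm), 10% Pd/C, EtOAc–MeOH (1:1), rt
Reagents that add atoms: none
Why: Catalytic hydrogenolysis cleaves the benzyl aryl ether cleanly, while the vinylogous-ester C2=C3 bond of the chromone and the methyl ethers are inert at 1 atm and room temperature.

**Step 7**
Reactants: 11 6'-hydroxy-5,6,7,2',3',4'-hexamethoxyflavone
Product: 13 5-hydroxy-2-(2-hydroxy-4,5,6-trimethoxyphenyl)-6,7-dimethoxy-4H-chromen-4-one (5,6'-dihydroxy-6,7,2',3',4'-pentamethoxyflavone), via bis(dichloroboryl) ether 12 (not isolated)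
Conditions: BCl3 (1 M in CH2Cl2, 3 equiv), CH2Cl2, −78 → 0 °C, 1–2 h; then H2O
Reagents that add atoms: none
Why: In this chelation-directed Lewis-acid ether cleavage BCl3 binds the C4 carbonyl and removes only the peri 5-O-methyl through a six-membered boron chelate, the other five methoxy groups having no neighbouring carbonyl and the 6'-phenol being released from its borate on hydrolysis.

**Compound list**
1 | 3,4,5-trimethoxyphenol | COc1cc(O)cc(OC)c1OC | starting material
2 | O,O-difluoroboron chelate of 3 (formed in the flask) | CC1=[O+][B-](F)(F)Oc2cc(OC)c(OC)c(OC)c21 | intermediate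
3 | 1-(2-hydroxy-4,5,6-trimethoxyphenyl)ethanone | CC(=O)c1c(O)cc(OC)c(OC)c1OC | intermediate
4 | 5-(benzyloxy)-1,2,3-trimethoxybenzene | COc1cc(OCc2ccccc2)cc(OC)c1OC | intermediate
5 | N-{[2-(benzyloxy)-4,5,6-trimethoxyphenyl]methylidene}-N-methylmethanaminium chloride (formed in the flask) | C[N+](C)=Cc1c(OCc2ccccc2)cc(OC)c(OC)c1OC.[Cl-] | intermediate
6 | 2-(benzyloxy)-4,5,6-trimethoxybenzaldehyde | O=Cc1c(OCc2ccccc2)cc(OC)c(OC)c1OC | intermediate
7 | 3-[2-(benzyloxy)-4,5,6-trimethoxyphenyl]-3-hydroxy-1-(2-hydroxy-4,5,6-trimethoxyphenyl)propan-1-one (racemic, formed in the flask) | COc1cc(O)c(C(=O)CC(O)c2c(OCc3ccccc3)cc(OC)c(OC)c2OC)c(OC)c1OC | intermediate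
8 | (E)-3-[2-(benzyloxy)-4,5,6-trimethoxyphenyl]-1-(2-hydroxy-4,5,6-trimethoxyphenyl)prop-2-en-1-one | COc1cc(O)c(C(=O)/C=C/c2c(OCc3ccccc3)cc(OC)c(OC)c2OC)c(OC)c1OC | intermediate
9 | 2-[2-(benzyloxy)-4,5,6-trimethoxyphenyl]-5,6,7-trimethoxychroman-4-one (racemic, formed in the flask) | COc1cc2OC(c3c(OCc4ccccc4)cc(OC)c(OC)c3OC)CC(=O)c2c(OC)c1OC | intermediate
10 | 2-[2-(benzyloxy)-4,5,6-trimethoxyphenyl]-5,6,7-trimethoxy-4H-chromen-4-one | COc1cc(OCc2ccccc2)c(-c2cc(=O)c3c(OC)c(OC)c(OC)cc3o2)c(OC)c1OC | intermediate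
11 | 2-(2-hydroxy-4,5,6-trimethoxyphenyl)-5,6,7-trimethoxy-4H-chromen-4-one | COc1cc(O)c(-c2cc(=O)c3c(OC)c(OC)c(OC)cc3o2)c(OC)c1OC | intermediate
12 | 5,6'-bis-O-(dichloroboryl) derivative of 13 (formed in the flask) | COc1cc(OB(Cl)Cl)c(-c2cc(=O)c3c(OB(Cl)Cl)c(OC)c(OC)cc3o2)c(OC)c1OC | intermediate
13 | 5,6'-dihydroxy-6,7,2',3',4'-pentamethoxyflavone | COc1cc(O)c(-c2cc(=O)c3c(O)c(OC)c(OC)cc3o2)c(OC)c1OC | target

**Totals**
Total step count: 7. Longest linear sequence: 6 steps (1 → 4 → 6 → 8 → 10 → 11 → 13); the acetophenone branch 1 → 3 joins at step 4.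

**Steps most likely to fail and their fallbacks**

Step 4 is the first risk: the aldehyde 6 is 2,6-disubstituted and electron-rich, and the ketone 3 is also hindered, so the aldol condensation may stall. The fallback forms the same C–C bond by an intermolecular crossed Claisen condensation at the diketone oxidation level. It sets out from aldehyde 6, with 3 as the ketone partner.
- Pinnick oxidation (NaClO2, NaH2PO4, 2-methyl-2-butene, t-BuOH/H2O) gives 2-(benzyloxy)-4,5,6-trimethoxybenzoic acid F1.
- Oxalyl chloride with catalytic DMF in CH2Cl2 gives 2-(benzyloxy)-4,5,6-trimethoxybenzoyl chloride F2.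
- F2 C-acylates the dilithium dianion of 3 (LiHMDS 3.5 equiv, THF, −78 → −10 °C) to give 1-[2-(benzyloxy)-4,5,6-trimethoxyphenyl]-3-(2-hydroxy-4,5,6-trimethoxyphenyl)propane-1,3-dione F3. Any O-acylated ester is carried to F3 by the excess base.
- Cyclodehydration (cat. H2SO4, AcOH, 60–90 °C) closes ring C and comes back to the route at flavone 10, bypassing 8 and step 5.
- If the acid also removes the benzyl group, the resulting diketone is symmetric, so closure from either phenol gives 11.

Step 5 is the second risk: HI formed at 130 °C may nick the benzyl or 5-methyl ether, and the hindered β-carbon may slow ring closure. The fallback separates ring closure from oxidation and changes the oxidant type. It sets out from chalcone 8, which is isomerised to the flavanone 9 (NaOAc, EtOH, reflux) and isolated. Flavanone 9 is then dehydrogenated by hydride abstraction with DDQ (dioxane, reflux), coming back to the route at flavone 10. This fallback makes no compound outside the list above (none, F0).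

Step 7 is the third risk: with the free 6'-phenol bound as a borate and excess BCl3 present, conversion may be incomplete or the neighbouring 6-OMe may also be cleaved. The fallback removes the free phenol from the demethylation step. It sets out from 11.
- Acetylation (Ac2O, pyridine, cat. DMAP, rt) gives 6'-acetoxy-5,6,7,2',3',4'-hexamethoxyflavone F4.
- BCl3 (1.2 equiv, CH2Cl2, −78 → 0 °C; then H2O) cleaves only the peri ether to give 6'-acetoxy-5-hydroxy-6,7,2',3',4'-pentamethoxyflavone F5.
- Mild methanolysis (K2CO3, MeOH, rt) comes back to the route at the target 13.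

**Further compounds**
F1 | step 4 | 2-(benzyloxy)-4,5,6-trimethoxybenzoic acid | OC(=O)c1c(OCc2ccccc2)cc(OC)c(OC)c1OC
F2 | step 4 | 2-(benzyloxy)-4,5,6-trimethoxybenzoyl chloride | ClC(=O)c1c(OCc2ccccc2)cc(OC)c(OC)c1OC
F3 | step 4 | 1-[2-(benzyloxy)-4,5,6-trimethoxyphenyl]-3-(2-hydroxy-4,5,6-trimethoxyphenyl)propane-1,3-dione | COc1cc(O)c(C(=O)CC(=O)c2c(OCc3ccccc3)cc(OC)c(OC)c2OC)c(OC)c1OC
F0 | step 5 | none | none
F4 | step 7 | 2-(2-acetoxy-4,5,6-trimethoxyphenyl)-5,6,7-trimethoxy-4H-chromen-4-one | COc1cc(OC(C)=O)c(-c2cc(=O)c3c(OC)c(OC)c(OC)cc3o2)c(OC)c1OC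
F5 | step 7 | 2-(2-acetoxy-4,5,6-trimethoxyphenyl)-5-hydroxy-6,7-dimethoxy-4H-chromen-4-one | COc1cc(OC(C)=O)c(-c2cc(=O)c3c(O)c(OC)c(OC)cc3o2)c(OC)c1OC
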